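## Retrosynthetic overview

- Target ⇐ (E)-allylic alcohol ⇐ (E)-γ-chloro acid ⇐ fused butenolide: the lactone C–O bond is replaced by C–Cl with inversion, the acid end becomes CH2Br, and the lactone ring fixes the alkene geometry.
- Butenolide (a temporary ring, formed after the carbocycle and opened again) ⇐ α-bromo cyclohexanone by carboxylate displacement and intramolecular Horner–Wadsworth–Emmons reaction.
- Cyclohexanone (the only ring of the target, formed first) ⇐ acyclic dibromomethyl ketone by a 6-endo bromine-atom-transfer radical cyclization that makes the ring C–C bond and the neopentyl C–Br bond together.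
- Dibromomethyl ketone ⇐ (R)-2-chloro-3,3-dimethylpent-4-enal (organocatalytic chlorination sets the absolute configuration) ⇐ prenol + ethyl vinyl ether (Claisen rearrangement).

Assumption: the (5R) enantiomer of the imidazolidinone catalyst is taken to give the (2R) chloro aldehyde (mirror image of the known (5S) to (2S) sense); if the sense is the reverse, the (5S) catalyst is used and nothing else changes.

## Route

Step 1
Reactants: 1 3-methylbut-2-en-1-ol (prenol); 2 ethyl vinyl ether
Product: 4 3,3-dimethylpent-4-enal, via prenyl vinyl ether 3 (not isolated)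
Conditions: Hg(OAc)2 (5 mol%), neat 2 (10 equiv), 35 °C; then PhMe, 130 °C, sealed tube
Reagents that add atoms: none
Why: Hg(OAc)2-catalysed vinyl ether exchange gives the allyl vinyl ether, which on heating undergoes the Claisen rearrangement ([3,3]-sigmatropic shift) through the tertiary allyl terminus to create the CMe2–CH=CH2 unit; no stereocentre is formed.

Step 2
Reactants: 4 3,3-dimethylpent-4-enal
Product: 5 (2R)-2-chloro-3,3-dimethylpent-4-enal
Conditions: (5R)-5-benzyl-2,2,3-trimethylimidazolidin-4-one·CF3CO2H (5 mol%), 2,3,4,5,6,6-hexachlorocyclohexa-2,4-dien-1-one (1.2 equiv), acetone, −30 °C; used cold without storage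
Reagents that add atoms: 2,3,4,5,6,6-hexachlorocyclohexa-2,4-dien-1-one, O=C1C(Cl)=C(Cl)C(Cl)=C(Cl)C1(Cl)Cl
Why: Enamine organocatalysis (MacMillan-type α-chlorination of aldehydes): the benzyl group of the imidazolidinone shields one face of the E-enamine so that chlorine is delivered to the other, setting the (2R) centre from which every later stereocentre is derived, and tert-alkyl-substituted acetaldehydes are expected to be tolerated.

Step 3
Reactants: 5 (2R)-2-chloro-3,3-dimethylpent-4-enal
Product: 6 (2R,3R)-1,1-dibromo-3-chloro-4,4-dimethylhex-5-en-2-ol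
Conditions: CH2Br2, LiN(iPr)2, THF, −90 °C; then 5, −90 °C; AcOH quench at −90 °C
Reagents that add atoms: dibromomethane, BrCBr
Why: Carbenoid 1,2-addition of dibromomethyllithium (the first stage of the Kowalski homologation) to the aldehyde at −90 °C outruns enolisation, so the C3 chloride centre is retained, and Cornforth control gives mainly the (2R) anti chlorohydrin, a centre that is removed again in step 4.

Step 4
Reactants: 6 (2R,3R)-1,1-dibromo-3-chloro-4,4-dimethylhex-5-en-2-ol
Product: 7 (3R)-1,1-dibromo-3-chloro-4,4-dimethylhex-5-en-2-one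
Conditions: Dess–Martin periodinane, CH2Cl2, 0 → 25 °C
Reagents that add atoms: none
Why: Dess–Martin oxidation under neutral conditions gives the dibromomethyl ketone without epimerising the α-chloro centre, whose proton is shielded by the neighbouring quaternary carbon.

Step 5
Reactants: 7 (3R)-1,1-dibromo-3-chloro-4,4-dimethylhex-5-en-2-one
Product: 8 (2R,4S)-4,6-dibromo-2-chloro-3,3-dimethylcyclohexan-1-one
Conditions: Et3B (0.2 equiv, in portions), trace air, PhH (0.01 M), 25 °C
Reagents that add atoms: none
Why: Proposed new method: a Kharasch-type bromine-atom-transfer radical cyclization in which an ethyl radical removes one bromine of the CHBr2 group, the α-bromo-α-keto radical closes in the 6-endo mode onto the terminal CH2 (the mode preferred by 2-oxohex-5-enyl radicals and the only one not blocked by the quaternary allylic carbon) to form the C5–C6 ring bond, and the resulting C4 ring radical abstracts bromine from a further molecule of 7 on the face opposite the axial C2 chlorine, setting C4 as (S) with bromine trans to chlorine and carrying the chain, while the α-bromo centre C6 is formed as interconverting epimers; the closest known reactions are the iodine-atom-transfer 6-endo cyclizations of α-iodo ketones and Kharasch additions of polyhaloalkanes to terminal alkenes.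

Step 6
Reactants: 8 (2R,4S)-4,6-dibromo-2-chloro-3,3-dimethylcyclohexan-1-one
Product: 10 (4S,6S,7aR)-6-bromo-4-chloro-5,5-dimethyl-5,6,7,7a-tetrahydro-1-benzofuran-2(4H)-one, via keto phosphonate ester 9 (not isolated)
Conditions: (EtO)2P(O)CH2CO2H (1.1 equiv), Cs2CO3 (1.1 equiv), MeCN, 0 → 25 °C
Reagents that add atoms: 2-(diethoxyphosphoryl)acetic acid, CCOP(=O)(CC(O)=O)OCC
Why: SN2 displacement of the activated α-keto bromide by the cesium carboxylate (inversion of the axial bromide epimer that is cis to chlorine, the epimers interconverting by bromide exchange) and intramolecular Horner–Wadsworth–Emmons olefination give the butenolide, whose ring holds the new carbonyl carbon syn to the oxygen-bearing carbon and thereby fixes the later E geometry, while carbonate equilibrates any C7a epimer through the 2-oxidofuran to the more stable (7aR) isomer having axial chlorine and equatorial bromine.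

Step 7
Reactants: 10 (4S,6S,7aR)-6-bromo-4-chloro-5,5-dimethyl-5,6,7,7a-tetrahydro-1-benzofuran-2(4H)-one
Product: 11 (2E)-2-[(2S,4S,6S)-4-bromo-2,6-dichloro-3,3-dimethylcyclohexylidene]acetic acid
Conditions: BCl3 (2 equiv, 1 M in CH2Cl2), CH2Cl2, −78 → −20 °C; then H2O, 0 °C
Reagents that add atoms: boron trichloride, ClB(Cl)Cl
Why: Lewis-acid-assisted alkyl–oxygen cleavage of the allylic lactone by chloride (SN2, as in boron trihalide openings of lactones) inverts the former C7a to give the C6 chloride cis to the C2 chloride, ionisation being disfavoured because the allyl cation would be conjugated to the acyl group, and the alkene leaves the ring with its geometry intact as E.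

Step 8
Reactants: 11 (2E)-2-[(2S,4S,6S)-4-bromo-2,6-dichloro-3,3-dimethylcyclohexylidene]acetic acid
Product: 12 (2E)-2-[(2S,4S,6S)-4-bromo-2,6-dichloro-3,3-dimethylcyclohexylidene]ethan-1-ol
Conditions: BH3·THF (1.5 equiv), THF, 0 °C; then H2O
Reagents that add atoms: none
Why: Borane reduction of the carboxylic acid via the acyloxyborane is chemoselective for CO2H over the C–Cl and C–Br bonds and the trisubstituted alkene at 0 °C, so the allylic alcohol forms with all stereocentres and the E-alkene unchanged.

Step 9
Reactants: 12 (2E)-2-[(2S,4S,6S)-4-bromo-2,6-dichloro-3,3-dimethylcyclohexylidene]ethan-1-ol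
Product: 13 (1S,2E,3S,5S)-5-bromo-2-(2-bromoethylidene)-1,3-dichloro-4,4-dimethylcyclohexane
Conditions: CBr4, PPh3, CH2Cl2, −20 → 0 °C
Reagents that add atoms: carbon tetrabromide, BrC(Br)(Br)Br
Why: Appel bromination, in which bromide displaces the alkoxyphosphonium group by SN2 at the primary allylic carbon without allylic transposition, gives the target with the three stereocentres and the E-alkene untouched.

## Compound list

1 | 3-methylbut-2-en-1-ol (prenol) | CC(C)=CCO | starting material
2 | ethyl vinyl ether | C=COCC | starting material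
3 | 3-methyl-1-(vinyloxy)but-2-ene (prenyl vinyl ether) | CC(C)=CCOC=C | intermediate
4 | 3,3-dimethylpent-4-enal | O=CCC(C)(C)C=C | intermediate
5 | (2R)-2-chloro-3,3-dimethylpent-4-enal | O=C[C@H](Cl)C(C)(C)C=C | intermediate
6 | (2R,3R)-1,1-dibromo-3-chloro-4,4-dimethylhex-5-en-2-ol (major anti isomer; the C2 epimer is carried on as well) | O[C@@H](C(Br)Br)[C@H](Cl)C(C)(C)C=C | intermediate
7 | (3R)-1,1-dibromo-3-chloro-4,4-dimethylhex-5-en-2-one | O=C(C(Br)Br)[C@H](Cl)C(C)(C)C=C | intermediate
8 | (2R,4S)-4,6-dibromo-2-chloro-3,3-dimethylcyclohexan-1-one (C6 epimers, interconverting) | CC1(C)[C@@H](Br)CC(Br)C(=O)[C@@H]1Cl | intermediate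
9 | (1R,3R,5S)-5-bromo-3-chloro-4,4-dimethyl-2-oxocyclohexyl 2-(diethoxyphosphoryl)acetate | CC1(C)[C@@H](Br)C[C@@H](OC(=O)CP(=O)(OCC)OCC)C(=O)[C@@H]1Cl | intermediate
10 | (4S,6S,7aR)-6-bromo-4-chloro-5,5-dimethyl-5,6,7,7a-tetrahydro-1-benzofuran-2(4H)-one | CC1(C)[C@@H](Br)C[C@H]2OC(=O)C=C2[C@@H]1Cl | intermediate
11 | (2E)-2-[(2S,4S,6S)-4-bromo-2,6-dichloro-3,3-dimethylcyclohexylidene]acetic acid | CC1(C)[C@@H](Br)C[C@H](Cl)/C(=C\C(O)=O)[C@@H]1Cl | intermediate
12 | (2E)-2-[(2S,4S,6S)-4-bromo-2,6-dichloro-3,3-dimethylcyclohexylidene]ethan-1-ol | CC1(C)[C@@H](Br)C[C@H](Cl)/C(=C\CO)[C@@H]1Cl | intermediate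
13 | (1S,2E,3S,5S)-5-bromo-2-(2-bromoethylidene)-1,3-dichloro-4,4-dimethylcyclohexane | CC1(C)[C@@H](Br)C[C@H](Cl)/C(=C\CBr)[C@@H]1Cl | target

## Step count and risks

Total step count: 9. Longest linear sequence: 9 (from prenol).

The three steps most likely to fail:

**Step 5 (radical ring closure).** The bromine chain may be short, 5-exo closure may compete, or bromine may be delivered cis to the chlorine. The fallback sets out from 7 and comes back at 8. KSC(S)OEt (1 equiv, acetone, 0 °C) replaces one bromine of 7 to give O-ethyl S-[(3R)-1-bromo-3-chloro-4,4-dimethyl-2-oxohex-5-en-1-yl] carbonodithioate F1. Dilauroyl peroxide (substoichiometric, 1,2-dichloroethane, reflux) then drives a degenerative xanthate-group-transfer 6-endo cyclization to O-ethyl S-[(1S,3R)-5-bromo-3-chloro-2,2-dimethyl-4-oxocyclohexyl] carbonodithioate F2. Radical exchange of the xanthate for bromine with ethyl 2-bromo-2-methylpropanoate and dilauroyl peroxide (chlorobenzene, reflux) returns 8. The ring closure is thus separated from the bromine delivery, whose donor and temperature can then be tuned for the trans isomer.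

**Step 6 (butenolide formation).** Carbonate may epimerise the chloro ketone, trigger a Favorskii-type contraction, or cause 1,3-elimination of the ring bromide. The fallback sets out from 8 and comes back at 10. HCO2Cs (DMF, 0 °C) displaces the α-keto bromide to give (1R,3R,5S)-5-bromo-3-chloro-4,4-dimethyl-2-oxocyclohexyl formate F3. Mild acidic methanolysis (MeOH, cat. TsOH) frees (2R,4S,6R)-4-bromo-2-chloro-6-hydroxy-3,3-dimethylcyclohexan-1-one F4. Ph3P=C=C=O (PhMe, 80 °C) then closes the butenolide 10 by O-acylation and intramolecular Wittig reaction with no added base.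

**Step 7 (lactone opening by chloride).** The allylic C–O bond may resist cleavage or ionise, which would lose the configuration at the new C–Cl centre, and HCl may add reversibly to the unsaturated acid. The fallback sets out from 10 and comes back at 12. iBu2AlH (CH2Cl2, −78 °C) reduces the lactone to (1R,2E,3S,5S)-5-bromo-3-chloro-2-(2-hydroxyethylidene)-4,4-dimethylcyclohexan-1-ol F5. TBSCl and imidazole (CH2Cl2, −20 °C) silylate the primary hydroxyl to give (1R,2E,3S,5S)-5-bromo-2-[2-(tert-butyldimethylsilyloxy)ethylidene]-3-chloro-4,4-dimethylcyclohexan-1-ol F6. Ph3P and CCl4 convert the secondary allylic alcohol with inversion to tert-butyl{(2E)-2-[(2S,4S,6S)-4-bromo-2,6-dichloro-3,3-dimethylcyclohexylidene]ethoxy}dimethylsilane F7. HF·pyridine (THF, 0 °C) removes the silyl group to give 12.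

Further compounds
F1 | step 5 | O-ethyl S-[(3R)-1-bromo-3-chloro-4,4-dimethyl-2-oxohex-5-en-1-yl] carbonodithioate | CCOC(=S)SC(Br)C(=O)[C@H](Cl)C(C)(C)C=C
F2 | step 5 | O-ethyl S-[(1S,3R)-5-bromo-3-chloro-2,2-dimethyl-4-oxocyclohexyl] carbonodithioate | CC1(C)[C@@H](SC(=S)OCC)CC(Br)C(=O)[C@@H]1Cl
F3 | step 6 | (1R,3R,5S)-5-bromo-3-chloro-4,4-dimethyl-2-oxocyclohexyl formate | CC1(C)[C@@H](Br)C[C@@H](OC=O)C(=O)[C@@H]1Cl
F4 | step 6 | (2R,4S,6R)-4-bromo-2-chloro-6-hydroxy-3,3-dimethylcyclohexan-1-one | CC1(C)[C@@H](Br)C[C@@H](O)C(=O)[C@@H]1Cl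
F5 | step 7 | (1R,2E,3S,5S)-5-bromo-3-chloro-2-(2-hydroxyethylidene)-4,4-dimethylcyclohexan-1-ol | CC1(C)[C@@H](Br)C[C@@H](O)/C(=C\CO)[C@@H]1Cl
F6 | step 7 | (1R,2E,3S,5S)-5-bromo-2-[2-(tert-butyldimethylsilyloxy)ethylidene]-3-chloro-4,4-dimethylcyclohexan-1-ol | CC1(C)[C@@H](Br)C[C@@H](O)/C(=C\CO[Si](C)(C)C(C)(C)C)[C@@H]1Cl
F7 | step 7 | tert-butyl{(2E)-2-[(2S,4S,6S)-4-bromo-2,6-dichloro-3,3-dimethylcyclohexylidene]ethoxy}dimethylsilane | CC1(C)[C@@H](Br)C[C@H](Cl)/C(=C\CO[Si](C)(C)C(C)(C)C)[C@@H]1Cl
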